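**Plan**

1. Ring numbering used here: C1 carries the dienyl chain, C4 the methyl group, C8=C9 is the Z alkene, C12 carries CO2H. The retrosynthesis cuts C4–C5 (ring closure), then C12=C13 (olefination), C11–C12 (phosphonate alkylation), and C9–C10 and C7–C8 (carbocupration of propyne).
2. Enabling feature: C13–C14–C1[C(=CH2)CH2–]–C2–C3–C4(CH3) is the skeleton of a limonene whose cyclohexene has been opened. Cleaving the cyclohexane-1,2-diol ring of 1 frees C4 as a methyl ketone (later a secondary carbinol electrophile flanked only by CH3 and CH2) and C13 as an aldehyde; C5 is a plain CH2 that can carry a removable phenylsulfonyl group.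
3. Forward: fragment 7 (C13–C4 with the complete side chain) and sulfonyl phosphonate 19 (C5–C12) are joined at C12=C13. The open chain is then closed to the 14-membered carbocycle by attack of the C5 carbanion on C4, and the sulfonyl group is removed.
4. Stereochemistry: C1 comes from the chiral pool (R-limonene series). C4 comes from enzymatic ketone reduction to the R carbinol, inverted during ring closure. C12 comes from Ru-catalysed asymmetric hydrogenation of the (E)-enoic acid. The Z alkene comes from syn carbocupration.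

Key step: step 13

Remark: the ligand antipode in step 12 is assigned by analogy with the (E)-2-methylbut-2-enoic acid series (ligand and product descriptors of the same sense); should the sense be opposite on this substrate, the (S)-ligand would be used.

Step 1
Reactants: 1 (1S,2S,4R)-1-methyl-4-(prop-1-en-2-yl)cyclohexane-1,2-diol
Product: 2 (3aS,5R,7aS)-2,2,7a-trimethyl-5-(prop-1-en-2-yl)hexahydro-1,3-benzodioxole
Conditions: 2,2-dimethoxypropane, camphorsulfonic acid (cat.), acetone, 25 °C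
Reagents that add atoms: 2,2-dimethoxypropane, COC(C)(C)OC
Why: Acid-catalysed acetal exchange (acetonide formation) on the trans-diol, reacting through its diequatorial chair, masks the two future carbonyl carbons (C4 and C13) against the alkyllithium of step 2 and touches no stereocentre.

Step 2
Reactants: 2 (3aS,5R,7aS)-2,2,7a-trimethyl-5-(prop-1-en-2-yl)hexahydro-1,3-benzodioxole; 3 1-bromo-3-methylbut-2-ene
Product: 5 (3aS,5R,7aS)-2,2,7a-trimethyl-5-(6-methylhepta-1,5-dien-2-yl)hexahydro-1,3-benzodioxole, via allyllithium 4 (not isolated)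
Conditions: nBuLi, TMEDA, hexane, 0 → 25 °C; then 3, THF, −78 → 0 °C
Reagents that add atoms: none
Why: Allylic lithiation of the isopropenyl methyl group (the kinetically preferred site, as for limonene itself) gives a symmetric 2-substituted allyllithium whose SN2 alkylation by the primary allylic bromide builds the 6-methylhepta-1,5-dien-2-yl chain without involving a stereocentre.

Step 3
Reactants: 5 (3aS,5R,7aS)-2,2,7a-trimethyl-5-(6-methylhepta-1,5-dien-2-yl)hexahydro-1,3-benzodioxole
Product: 7 (3R)-3-(6-methylhepta-1,5-dien-2-yl)-6-oxoheptanal, via diol 6 (not isolated)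
Conditions: H5IO6, THF/H2O, 0 → 25 °C
Reagents that add atoms: none
Why: Periodic acid hydrolyses the acetonide and cleaves the liberated vicinal diol (Malaprade glycol cleavage) to the C13 aldehyde and the C4 methyl ketone, while the three alkenes and the C1 stereocentre (α to neither carbonyl) are inert.

Step 4
Reactants: 8 (3-bromopropyl)(phenyl)sulfane; 9 propyne; 10 oxirane
Product: 14 (3Z)-4-methyl-7-(phenylsulfanyl)hept-3-en-1-ol, via Grignard reagent 11 (not isolated), via alkylcopper 12 (not isolated), via alkenylcopper 13 (not isolated)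
Conditions: Mg, Et2O; CuBr·SMe2, Et2O/SMe2, −45 °C; 9, −25 °C; hex-1-ynyllithium (from hex-1-yne and nBuLi), HMPA, −78 °C; 10, −78 → −20 °C; aq. NH4Cl
Reagents that add atoms: none
Why: Normant carbocupration adds the alkylcopper syn across propyne with copper on the terminal carbon, and the alkenylcopper, activated as its hexynyl cuprate, opens oxirane with retention, so the C7 chain and C10 end up cis on the trisubstituted C8=C9 alkene (Z).

Step 5
Reactants: 14 (3Z)-4-methyl-7-(phenylsulfanyl)hept-3-en-1-ol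
Product: 15 (3Z)-4-methyl-7-(phenylsulfonyl)hept-3-en-1-ol
Conditions: (NH4)6Mo7O24·4H2O (cat.), 30% H2O2, EtOH, 0 → 25 °C
Reagents that add atoms: hydrogen peroxide, OO
Why: Molybdate-catalysed peroxide oxidation should take the sulfide through the sulfoxide to the sulfone much faster than it epoxidises the trisubstituted alkene, installing the carbanion-stabilising and later removable group at C5.

Step 6
Reactants: 15 (3Z)-4-methyl-7-(phenylsulfonyl)hept-3-en-1-ol
Product: 16 {[(4Z)-7-iodo-4-methylhept-4-en-1-yl]sulfonyl}benzene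
Conditions: I2, PPh3, imidazole, CH2Cl2, 0 °C
Reagents that add atoms: iodine, II
Why: Appel-type iodination converts the primary alcohol into the primary iodide by SN2 at C11 without affecting the alkene geometry.

Step 7
Reactants: 16 {[(4Z)-7-iodo-4-methylhept-4-en-1-yl]sulfonyl}benzene; 17 prop-2-en-1-yl (diethoxyphosphoryl)acetate
Product: 19 prop-2-en-1-yl (5Z)-2-(diethoxyphosphoryl)-6-methyl-9-(phenylsulfonyl)non-5-enoate, via sodium phosphonoacetate 18 (not isolated)
Conditions: NaH, DMF, 0 °C; then 16, 50 °C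
Reagents that add atoms: none
Why: C-alkylation of the stabilised phosphonoacetate anion (SN2 at the primary iodide) forms the C11–C12 bond, and the weakly basic anion should neither deprotonate the sulfone α-CH2 nor eliminate the homoallylic iodide.

Step 8
Reactants: 19 prop-2-en-1-yl (5Z)-2-(diethoxyphosphoryl)-6-methyl-9-(phenylsulfonyl)non-5-enoate; 7 (3R)-3-(6-methylhepta-1,5-dien-2-yl)-6-oxoheptanal
Product: 21 prop-2-en-1-yl (2E,5R)-5-(6-methylhepta-1,5-dien-2-yl)-2-[(3Z)-4-methyl-7-(phenylsulfonyl)hept-3-en-1-yl]-8-oxonon-2-enoate, via sodium phosphonate 20 (not isolated)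
Conditions: NaH (1.0 equiv), THF, 0 °C; then 7, −20 → 25 °C
Reagents that add atoms: none
Why: Horner–Wadsworth–Emmons olefination is chemoselective for the aldehyde over the methyl ketone and should favour the (E)-trisubstituted enoate (ester trans to C14), forming C12=C13, with one equivalent of preformed anion limiting aldol reactions of 7.

Step 9
Reactants: 21 prop-2-en-1-yl (2E,5R)-5-(6-methylhepta-1,5-dien-2-yl)-2-[(3Z)-4-methyl-7-(phenylsulfonyl)hept-3-en-1-yl]-8-oxonon-2-enoate
Product: 22 prop-2-en-1-yl (2E,5R,8R)-8-hydroxy-5-(6-methylhepta-1,5-dien-2-yl)-2-[(3Z)-4-methyl-7-(phenylsulfonyl)hept-3-en-1-yl]non-2-enoate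
Conditions: (R)-selective ketoreductase (NADPH-dependent alcohol dehydrogenase of the Lactobacillus kefir type), NADP+ (cat.), iPrOH, phosphate buffer pH 7, MgCl2, 30 °C
Reagents that add atoms: none
Why: Enzymatic carbonyl reduction by an anti-Prelog ketoreductase, which tells the methyl from the CH2 substituent of a 2-alkanone far better than small chiral hydride reagents, should set the C4 carbinol as R with hydride from NADPH recycled by isopropanol, leaving ester, enoate and sulfone alone.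

Step 10
Reactants: 22 prop-2-en-1-yl (2E,5R,8R)-8-hydroxy-5-(6-methylhepta-1,5-dien-2-yl)-2-[(3Z)-4-methyl-7-(phenylsulfonyl)hept-3-en-1-yl]non-2-enoate
Product: 23 prop-2-en-1-yl (2E,5R,8R)-5-(6-methylhepta-1,5-dien-2-yl)-2-[(3Z)-4-methyl-7-(phenylsulfonyl)hept-3-en-1-yl]-8-[(4-methylphenyl)sulfonyloxy]non-2-enoate
Conditions: TsCl, pyridine, DMAP (cat.), CH2Cl2, 0 → 25 °C
Reagents that add atoms: 4-methylbenzenesulfonyl chloride, Cc1ccc(cc1)S(=O)(=O)Cl
Why: O-Sulfonylation of the secondary alcohol breaks no C–O bond, so the C4 configuration is retained, and it is done while the acid is still an allyl ester so that no mixed anhydride can form.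

Step 11
Reactants: 23 prop-2-en-1-yl (2E,5R,8R)-5-(6-methylhepta-1,5-dien-2-yl)-2-[(3Z)-4-methyl-7-(phenylsulfonyl)hept-3-en-1-yl]-8-[(4-methylphenyl)sulfonyloxy]non-2-enoate
Product: 24 (2E,5R,8R)-5-(6-methylhepta-1,5-dien-2-yl)-2-[(3Z)-4-methyl-7-(phenylsulfonyl)hept-3-en-1-yl]-8-[(4-methylphenyl)sulfonyloxy]non-2-enoic acid
Conditions: Pd(PPh3)4 (cat.), morpholine, THF, 0 °C
Reagents that add atoms: none
Why: Tsuji–Trost deallylation ionises the allyl ester on Pd(PPh3)4 and morpholine traps the allyl fragment, freeing the carboxylic acid under neutral conditions that should leave the secondary tosylate and the enoate intact.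

Step 12
Reactants: 24 (2E,5R,8R)-5-(6-methylhepta-1,5-dien-2-yl)-2-[(3Z)-4-methyl-7-(phenylsulfonyl)hept-3-en-1-yl]-8-[(4-methylphenyl)sulfonyloxy]non-2-enoic acid
Product: 25 (2R,5S,8R)-5-(6-methylhepta-1,5-dien-2-yl)-2-[(3Z)-4-methyl-7-(phenylsulfonyl)hept-3-en-1-yl]-8-[(4-methylphenyl)sulfonyloxy]nonanoic acid
Conditions: Ru(OAc)2[(R)-H8-BINAP] (cat.), H2 (4 atm), MeOH/THF, 20 °C
Reagents that add atoms: none
Why: Carboxylate-directed asymmetric hydrogenation of the geometrically pure (E)-2-alkyl-2-alkenoic acid (tiglic acid class) should set C12 as R under ligand control and leave the isolated alkenes, which carry no coordinating group, untouched.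

Step 13
Reactants: 25 (2R,5S,8R)-5-(6-methylhepta-1,5-dien-2-yl)-2-[(3Z)-4-methyl-7-(phenylsulfonyl)hept-3-en-1-yl]-8-[(4-methylphenyl)sulfonyloxy]nonanoic acid
Product: 27 (1R,4Z,9S,12S)-5,9-dimethyl-12-(6-methylhepta-1,5-dien-2-yl)-8-(phenylsulfonyl)cyclotetradec-4-ene-1-carboxylic acid (both C8 epimers), via dilithium dianion 26 (not isolated)
Conditions: LiN(iPr)2 (2.1 equiv), THF, −78 °C, 0.002 M; DMPU, −78 → 25 °C; aq. HCl
Reagents that add atoms: none
Why: Proposed new method: two equivalents of lithium diisopropylamide give the carboxylate/α-sulfonyl carbanion dianion 26, whose C5 carbanion displaces the C4 tosylate by backside SN2 attack; the closest known reaction types are the intermolecular alkylation of α-sulfonyl carbanions by secondary sulfonates with inversion and the macrocyclisation of sulfonyl carbanions onto primary allylic halides or epoxides. The 14-membered carbocycle closes in the 14-exo-tet mode, the leaving oxygen lying outside the new ring. C4 is controlled by the substrate: the R carbinol configuration set enzymatically in step 9 is inverted stereospecifically, which gives the methyl-bearing centre of 28, whereas the sulfonyl-bearing C5 centre forms as a mixture that step 14 erases. The step needs C- over O-alkylation, substitution over elimination and ring closure over oligomerisation: the carboxylate is a far weaker nucleophile than the carbanion and could only close a 9-membered lactone, the acyclic CH3–CH(OTs)–CH2 unit is an unhindered secondary sulfonate, and high dilution with DMPU favours the intramolecular path. Keeping C12 as a lithium carboxylate also makes its α-hydrogen too weakly acidic to be removed, so the centre set in step 12 can neither epimerise nor close the competing 7-membered ring onto C4.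

Step 14
Reactants: 27 (1R,4Z,9S,12S)-5,9-dimethyl-12-(6-methylhepta-1,5-dien-2-yl)-8-(phenylsulfonyl)cyclotetradec-4-ene-1-carboxylic acid
Product: 28 (1R,4Z,9R,12R)-5,9-dimethyl-12-(6-methylhepta-1,5-dien-2-yl)cyclotetradec-4-ene-1-carboxylic acid
Conditions: 6% Na(Hg), Na2HPO4, MeOH/THF, −20 → 0 °C; then dilute HCl
Reagents that add atoms: none
Why: Reductive desulfonylation by single-electron transfer from Na(Hg) cleaves the C5–S bond and protonates the resulting carbanion, erasing the C5 epimers without affecting the isolated alkenes or the three stereocentres.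

**Compound list**

1 | (1S,2S,4R)-1-methyl-4-(prop-1-en-2-yl)cyclohexane-1,2-diol (limonene-1,2-diol of the R-limonene series) | CC(=C)[C@@H]1CC[C@](C)(O)[C@@H](O)C1 | starting material
2 | (3aS,5R,7aS)-2,2,7a-trimethyl-5-(prop-1-en-2-yl)hexahydro-1,3-benzodioxole (acetonide of 1) | CC(=C)[C@@H]1CC[C@]2(C)OC(C)(C)O[C@H]2C1 | intermediate
3 | 1-bromo-3-methylbut-2-ene (prenyl bromide) | CC(C)=CCBr | starting material
4 | {2-[(3aS,5R,7aS)-2,2,7a-trimethylhexahydro-1,3-benzodioxol-5-yl]prop-2-en-1-yl}lithium | [Li]CC(=C)[C@@H]1CC[C@]2(C)OC(C)(C)O[C@H]2C1 | intermediate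
5 | (3aS,5R,7aS)-2,2,7a-trimethyl-5-(6-methylhepta-1,5-dien-2-yl)hexahydro-1,3-benzodioxole | CC(C)=CCCC(=C)[C@@H]1CC[C@]2(C)OC(C)(C)O[C@H]2C1 | intermediate
6 | (1S,2S,4R)-1-methyl-4-(6-methylhepta-1,5-dien-2-yl)cyclohexane-1,2-diol | CC(C)=CCCC(=C)[C@@H]1CC[C@](C)(O)[C@@H](O)C1 | intermediate
7 | (3R)-3-(6-methylhepta-1,5-dien-2-yl)-6-oxoheptanal | C=C(CCC=C(C)C)[C@@H](CC=O)CCC(C)=O | intermediate
8 | (3-bromopropyl)(phenyl)sulfane | BrCCCSc1ccccc1 | starting material
9 | propyne | CC#C | starting material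
10 | oxirane (ethylene oxide) | C1CO1 | starting material
11 | [3-(phenylsulfanyl)propyl]magnesium bromide | Br[Mg]CCCSc1ccccc1 | intermediate
12 | [3-(phenylsulfanyl)propyl]copper | [Cu]CCCSc1ccccc1 | intermediate
13 | [(1Z)-2-methyl-5-(phenylsulfanyl)pent-1-en-1-yl]copper | [Cu]/C=C(C)\CCCSc1ccccc1 | intermediate
14 | (3Z)-4-methyl-7-(phenylsulfanyl)hept-3-en-1-ol | OCC/C=C(C)\CCCSc1ccccc1 | intermediate
15 | (3Z)-4-methyl-7-(phenylsulfonyl)hept-3-en-1-ol | OCC/C=C(C)\CCCS(=O)(=O)c1ccccc1 | intermediate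
16 | {[(4Z)-7-iodo-4-methylhept-4-en-1-yl]sulfonyl}benzene | ICC/C=C(C)\CCCS(=O)(=O)c1ccccc1 | intermediate
17 | prop-2-en-1-yl (diethoxyphosphoryl)acetate (allyl diethylphosphonoacetate) | C=CCOC(=O)CP(=O)(OCC)OCC | starting material
18 | sodium salt of 17 | C=CCOC(=O)[CH-]P(=O)(OCC)OCC.[Na+] | intermediate
19 | prop-2-en-1-yl (5Z)-2-(diethoxyphosphoryl)-6-methyl-9-(phenylsulfonyl)non-5-enoate (racemic at C2) | C=CCOC(=O)C(CC/C=C(C)\CCCS(=O)(=O)c1ccccc1)P(=O)(OCC)OCC | intermediate
20 | sodium salt of 19 | C=CCOC(=O)[C-](CC/C=C(C)\CCCS(=O)(=O)c1ccccc1)P(=O)(OCC)OCC.[Na+] | intermediate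
21 | prop-2-en-1-yl (2E,5R)-5-(6-methylhepta-1,5-dien-2-yl)-2-[(3Z)-4-methyl-7-(phenylsulfonyl)hept-3-en-1-yl]-8-oxonon-2-enoate | C=CCOC(=O)/C(CC/C=C(C)\CCCS(=O)(=O)c1ccccc1)=C/C[C@@H](CCC(C)=O)C(=C)CCC=C(C)C | intermediate
22 | prop-2-en-1-yl (2E,5R,8R)-8-hydroxy-5-(6-methylhepta-1,5-dien-2-yl)-2-[(3Z)-4-methyl-7-(phenylsulfonyl)hept-3-en-1-yl]non-2-enoate | C=CCOC(=O)/C(CC/C=C(C)\CCCS(=O)(=O)c1ccccc1)=C/C[C@@H](CC[C@@H](C)O)C(=C)CCC=C(C)C | intermediate
23 | prop-2-en-1-yl (2E,5R,8R)-5-(6-methylhepta-1,5-dien-2-yl)-2-[(3Z)-4-methyl-7-(phenylsulfonyl)hept-3-en-1-yl]-8-[(4-methylphenyl)sulfonyloxy]non-2-enoate | C=CCOC(=O)/C(CC/C=C(C)\CCCS(=O)(=O)c1ccccc1)=C/C[C@@H](CC[C@@H](C)OS(=O)(=O)c1ccc(C)cc1)C(=C)CCC=C(C)C | intermediate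
24 | (2E,5R,8R)-5-(6-methylhepta-1,5-dien-2-yl)-2-[(3Z)-4-methyl-7-(phenylsulfonyl)hept-3-en-1-yl]-8-[(4-methylphenyl)sulfonyloxy]non-2-enoic acid | OC(=O)/C(CC/C=C(C)\CCCS(=O)(=O)c1ccccc1)=C/C[C@@H](CC[C@@H](C)OS(=O)(=O)c1ccc(C)cc1)C(=C)CCC=C(C)C | intermediate
25 | (2R,5S,8R)-5-(6-methylhepta-1,5-dien-2-yl)-2-[(3Z)-4-methyl-7-(phenylsulfonyl)hept-3-en-1-yl]-8-[(4-methylphenyl)sulfonyloxy]nonanoic acid (C5 unchanged in space from 24; its descriptor changes by priority only) | OC(=O)[C@H](CC/C=C(C)\CCCS(=O)(=O)c1ccccc1)CC[C@@H](CC[C@@H](C)OS(=O)(=O)c1ccc(C)cc1)C(=C)CCC=C(C)C | intermediate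
26 | dilithium salt of 25 (carboxylate and α-sulfonyl carbanion at C5) | [Li+].[Li+].[O-]C(=O)[C@H](CC/C=C(C)\CC[CH-]S(=O)(=O)c1ccccc1)CC[C@@H](CC[C@@H](C)OS(=O)(=O)c1ccc(C)cc1)C(=C)CCC=C(C)C | intermediate
27 | (1R,4Z,9S,12S)-5,9-dimethyl-12-(6-methylhepta-1,5-dien-2-yl)-8-(phenylsulfonyl)cyclotetradec-4-ene-1-carboxylic acid, both C8 epimers (C9 and C12 arranged in space as in 28; descriptors differ by priority only) | C=C(CCC=C(C)C)[C@@H]1CC[C@H](C)C(S(=O)(=O)c2ccccc2)CC/C(C)=C\CC[C@@H](C(=O)O)CC1 | intermediate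
28 | (1R,4Z,9R,12R)-5,9-dimethyl-12-(6-methylhepta-1,5-dien-2-yl)cyclotetradec-4-ene-1-carboxylic acid | C=C(CCC=C(C)C)[C@@H]1CC[C@H](C)CCC/C(C)=C\CC[C@@H](C(=O)O)CC1 | target

**Step count**

Total: 14 steps. Longest linear sequence: 11 steps (steps 4 to 14, from 8 to 28).

**Steps most likely to fail**

Step 13. Elimination of the secondary sulfonate by the carbanion, attack at sulfonyl sulfur, or intermolecular alkylation may outrun the 14-membered closure. The fallback uses known chemistry: the C4–C5 bond is made between fragments and the ring is closed at C12=C13. It sets out from 7 and 19.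
- Selective acetalisation of the aldehyde of 7 (CH(OMe)3, pyridinium tosylate, MeOH) would give (5R)-7,7-dimethoxy-5-(6-methylhepta-1,5-dien-2-yl)heptan-2-one F1.
- The ketoreductase of step 9 would give (2R,5R)-7,7-dimethoxy-5-(6-methylhepta-1,5-dien-2-yl)heptan-2-ol F2.
- TsCl/pyridine would give (2R,5R)-7,7-dimethoxy-5-(6-methylhepta-1,5-dien-2-yl)heptan-2-yl 4-methylbenzenesulfonate F3.
- Treating 19 with NaH and then nBuLi (THF/DMPU, −78 °C) would give the sodium lithium dianion of 19 F4. Its more basic α-sulfonyl carbon would be alkylated by F3 with inversion (intermolecular SN2 of sulfonyl carbanions on secondary sulfonates) to give prop-2-en-1-yl (5Z,10S,13R)-2-(diethoxyphosphoryl)-13-(2,2-dimethoxyethyl)-6,10,18-trimethyl-14-methylidene-9-(phenylsulfonyl)nonadeca-5,17-dienoate F5.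
- Pyridinium tosylate in acetone/H2O would free the aldehyde, prop-2-en-1-yl (5Z,10S,13R)-2-(diethoxyphosphoryl)-6,10,18-trimethyl-14-methylidene-13-(2-oxoethyl)-9-(phenylsulfonyl)nonadeca-5,17-dienoate F6.
- Intramolecular Horner–Wadsworth–Emmons olefination (LiCl, DBU, MeCN, high dilution) would close the ring as prop-2-en-1-yl (1E,4R,7S,11Z)-7,11-dimethyl-4-(6-methylhepta-1,5-dien-2-yl)-8-(phenylsulfonyl)cyclotetradeca-1,11-diene-1-carboxylate F7.
- Pd(PPh3)4/morpholine would give (1E,4R,7S,11Z)-7,11-dimethyl-4-(6-methylhepta-1,5-dien-2-yl)-8-(phenylsulfonyl)cyclotetradeca-1,11-diene-1-carboxylic acid F8. Hydrogenation as in step 12 comes back to the route at 27.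

Step 2. The allyllithium may attack the tertiary terminus of the prenyl electrophile (SN2′), and over-metalation may occur, giving regioisomeric or doubly alkylated chains. The fallback sets out from 2 through the same allyllithium 4. Trapping with oxirane (THF, −78 → 0 °C), which cannot react in an SN2′ sense, would give 4-[(3aS,5R,7aS)-2,2,7a-trimethylhexahydro-1,3-benzodioxol-5-yl]pent-4-en-1-ol F9. Dess–Martin oxidation would give 4-[(3aS,5R,7aS)-2,2,7a-trimethylhexahydro-1,3-benzodioxol-5-yl]pent-4-enal F10. Wittig olefination with the ylide from isopropyltriphenylphosphonium iodide and nBuLi comes back to the route at 5.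

Step 8. Incomplete E selectivity of the olefination and base-induced intramolecular aldol condensation of the keto-aldehyde may occur; a geometric mixture would erode the enantioselectivity of step 12. The fallback sets out from 16. Alkylation of allyl (triphenylphosphoranylidene)acetate with 16 (EtOAc, reflux) would give {(4Z)-5-methyl-8-(phenylsulfonyl)-1-[(prop-2-en-1-yloxy)carbonyl]oct-4-en-1-yl}triphenylphosphonium iodide F11. Aqueous NaOH/CH2Cl2 would give the α-substituted stabilised ylide prop-2-en-1-yl (5Z)-6-methyl-9-(phenylsulfonyl)-2-(triphenyl-λ5-phosphanylidene)non-5-enoate F12. Base-free Wittig olefination of 7 (toluene, 60 °C), which is aldehyde-selective and strongly E-selective for this ylide class, comes back to the route at 21.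

**Further compounds**

F1 | step 13 | (5R)-7,7-dimethoxy-5-(6-methylhepta-1,5-dien-2-yl)heptan-2-one | C=C(CCC=C(C)C)[C@@H](CC(OC)OC)CCC(C)=O
F2 | step 13 | (2R,5R)-7,7-dimethoxy-5-(6-methylhepta-1,5-dien-2-yl)heptan-2-ol | C=C(CCC=C(C)C)[C@@H](CC(OC)OC)CC[C@@H](C)O
F3 | step 13 | (2R,5R)-7,7-dimethoxy-5-(6-methylhepta-1,5-dien-2-yl)heptan-2-yl 4-methylbenzenesulfonate | C=C(CCC=C(C)C)[C@@H](CC(OC)OC)CC[C@@H](C)OS(=O)(=O)c1ccc(C)cc1
F4 | step 13 | sodium lithium dianion of 19 (phosphonoacetate carbanion and α-sulfonyl carbanion) | C=CCOC(=O)[C-](CC/C=C(C)\CC[CH-]S(=O)(=O)c1ccccc1)P(=O)(OCC)OCC.[Na+].[Li+]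
F5 | step 13 | prop-2-en-1-yl (5Z,10S,13R)-2-(diethoxyphosphoryl)-13-(2,2-dimethoxyethyl)-6,10,18-trimethyl-14-methylidene-9-(phenylsulfonyl)nonadeca-5,17-dienoate | C=CCOC(=O)C(P(=O)(OCC)OCC)CC/C=C(C)\CCC(S(=O)(=O)c1ccccc1)[C@@H](C)CC[C@H](CC(OC)OC)C(=C)CCC=C(C)C
F6 | step 13 | prop-2-en-1-yl (5Z,10S,13R)-2-(diethoxyphosphoryl)-6,10,18-trimethyl-14-methylidene-13-(2-oxoethyl)-9-(phenylsulfonyl)nonadeca-5,17-dienoate | C=CCOC(=O)C(P(=O)(OCC)OCC)CC/C=C(C)\CCC(S(=O)(=O)c1ccccc1)[C@@H](C)CC[C@H](CC=O)C(=C)CCC=C(C)C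
F7 | step 13 | prop-2-en-1-yl (1E,4R,7S,11Z)-7,11-dimethyl-4-(6-methylhepta-1,5-dien-2-yl)-8-(phenylsulfonyl)cyclotetradeca-1,11-diene-1-carboxylate | C=C(CCC=C(C)C)[C@@H]1CC[C@H](C)C(S(=O)(=O)c2ccccc2)CC/C(C)=C\CC/C(C(=O)OCC=C)=C\C1
F8 | step 13 | (1E,4R,7S,11Z)-7,11-dimethyl-4-(6-methylhepta-1,5-dien-2-yl)-8-(phenylsulfonyl)cyclotetradeca-1,11-diene-1-carboxylic acid | C=C(CCC=C(C)C)[C@@H]1CC[C@H](C)C(S(=O)(=O)c2ccccc2)CC/C(C)=C\CC/C(C(=O)O)=C\C1
F9 | step 2 | 4-[(3aS,5R,7aS)-2,2,7a-trimethylhexahydro-1,3-benzodioxol-5-yl]pent-4-en-1-ol | OCCCC(=C)[C@@H]1CC[C@]2(C)OC(C)(C)O[C@H]2C1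
F10 | step 2 | 4-[(3aS,5R,7aS)-2,2,7a-trimethylhexahydro-1,3-benzodioxol-5-yl]pent-4-enal | O=CCCC(=C)[C@@H]1CC[C@]2(C)OC(C)(C)O[C@H]2C1
F11 | step 8 | {(4Z)-5-methyl-8-(phenylsulfonyl)-1-[(prop-2-en-1-yloxy)carbonyl]oct-4-en-1-yl}triphenylphosphonium iodide | C=CCOC(=O)C(CC/C=C(C)\CCCS(=O)(=O)c1ccccc1)[P+](c1ccccc1)(c1ccccc1)c1ccccc1.[I-]
F12 | step 8 | prop-2-en-1-yl (5Z)-6-methyl-9-(phenylsulfonyl)-2-(triphenyl-λ5-phosphanylidene)non-5-enoate | C=CCOC(=O)C(CC/C=C(C)\CCCS(=O)(=O)c1ccccc1)=P(c1ccccc1)(c1ccccc1)c1ccccc1
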